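**Strategy.** Ring B is disconnected at C6–C7. The key step exploits the neopentyl C6 methylene on the quaternary ring A carbon C5 and the isopropenyl-bearing C7. C6 resists ionic substitution, but as a radical made from its iodide it has no β-hydrogen to lose. It adds 6-exo to C7 of a C7=C11 dimethylvinyl group, and cobalt-mediated loss of a methyl hydrogen leaves the C11 isopropenyl group. One operation closes ring B, forms C6–C7 and sets C7. The precursor is a ring A cyclohexanone (C2 ketone, cis C4/C5 methyls, C5 iodomethyl) whose C10 carries a cis-dioxolane (C8/C9 acetonide) ending in the dimethylvinyl group. It is assembled by Diels–Alder reaction of tiglaldehyde with an L-erythrose-derived silyloxydiene.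

Key step: step 10

Assumption: eremophilane numbering is used for all intermediates (C1–C10 ring carbons, ketone at C2, C6 the ring B methylene, C7 the isopropenyl-bearing carbon, C11 its central carbon); the anomeric centre of 1, 2 and 4 is an equilibrating mixture and is left unspecified in the SMILES.

Step 1
Reactants: 1 L-arabinose
Product: 2 3,4-O-isopropylidene-L-arabinopyranose
Conditions: Me2C(OMe)2, TsOH·H2O (cat.), DMF, rt
Reagents that add atoms: 2,2-dimethoxypropane, COC(C)(C)OC
Why: Acid-catalysed acetal exchange takes the cis-3,4-diol of the pyranose into the acetonide and leaves O1 and O2 free for the glycol cleavage that follows.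

Step 2
Reactants: 2 3,4-O-isopropylidene-L-arabinopyranose
Product: 4 2,3-O-isopropylidene-L-erythrose (furanose lactol), via formate ester 3 (not isolated)
Conditions: NaIO4, H2O, 0 °C to rt; then Na2CO3
Reagents that add atoms: none
Why: Periodate glycol cleavage of the C1–C2 hydroxy-hemiacetal excises C1 as a formate ester, whose mild hydrolysis lets the lactol close; the two stereocentres (future C8 and C9) come unchanged from the sugar.

Step 3
Reactants: 4 2,3-O-isopropylidene-L-erythrose
Product: 5 [(4S,5R)-2,2-dimethyl-5-(2-methylprop-1-en-1-yl)-1,3-dioxolan-4-yl]methanol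
Conditions: i-PrPPh3I, n-BuLi, THF, 0 °C; then 4, 0 °C to rt
Reagents that add atoms: isopropyltriphenylphosphonium iodide, CC(C)[P+](c1ccccc1)(c1ccccc1)c1ccccc1.[I-]
Why: Wittig olefination of the lactol through its open aldehyde form installs the C7=C11 dimethylvinyl terminus (the lactol carbon becomes C7) and frees the primary hydroxyl on the carbon next to C9.

Step 4
Reactants: 5 [(4S,5R)-2,2-dimethyl-5-(2-methylprop-1-en-1-yl)-1,3-dioxolan-4-yl]methanol
Product: 7 (3E)-4-[(4S,5R)-2,2-dimethyl-5-(2-methylprop-1-en-1-yl)-1,3-dioxolan-4-yl]but-3-en-2-one, via dioxolane aldehyde 6 (not isolated)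
Conditions: Dess–Martin periodinane, CH2Cl2, 0 °C to rt; then Ph3P=CHC(O)CH3, rt
Reagents that add atoms: 1-(triphenyl-λ5-phosphanylidene)propan-2-one, CC(=O)C=P(c1ccccc1)(c1ccccc1)c1ccccc1
Why: Dess–Martin oxidation followed in the same flask by an E-selective Wittig reaction with the stabilised, non-basic ylide traps the epimerisable cis-aldehyde at once and gives the enone that holds C10, C1, C2 and C3.

Step 5
Reactants: 7 (3E)-4-[(4S,5R)-2,2-dimethyl-5-(2-methylprop-1-en-1-yl)-1,3-dioxolan-4-yl]but-3-en-2-one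
Product: 8 triisopropyl({(3E)-4-[(4S,5R)-2,2-dimethyl-5-(2-methylprop-1-en-1-yl)-1,3-dioxolan-4-yl]buta-1,3-dien-2-yl}oxy)silane
Conditions: TIPSOTf, Et3N, CH2Cl2, 0 °C
Reagents that add atoms: triisopropylsilyl trifluoromethanesulfonate, CC(C)[Si](C(C)C)(C(C)C)OS(=O)(=O)C(F)(F)F
Why: Soft enolisation of the methyl ketone (silyl triflate and amine) gives the cross-conjugated 2-silyloxydiene, and the bulky silyl group makes the dienol ether robust enough for Lewis acid catalysis.

Step 6
Reactants: 8 the silyloxydiene; 9 tiglaldehyde ((E)-2-methylbut-2-enal)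
Product: 10 (1R,2S,6S)-2-[(4S,5R)-2,2-dimethyl-5-(2-methylprop-1-en-1-yl)-1,3-dioxolan-4-yl]-1,6-dimethyl-4-[(triisopropylsilyl)oxy]cyclohex-3-ene-1-carbaldehyde (ring A; C5 = ring C1, C10 = ring C2, C4 = ring C6)
Conditions: (R)-3,3-diphenyl-1-(o-tolyl)tetrahydro-1H,3H-pyrrolo[1,2-c][1,3,2]oxazaborole·HNTf2 (20 mol %), CH2Cl2, −78 to −40 °C
Reagents that add atoms: none
Why: Catalytic enantioselective Diels–Alder reaction, in which the 2-silyloxy group (para) and the C10 substituent (ortho) send C3 to the enal β-carbon (C4) and C10 to the α-carbon (C5), the E-enal puts the C4 and C5 methyls cis, endo approach with both methyls exo places the formyl carbon C6 cis to the dioxolane on C10, and the catalyst, holding the s-trans enal through boron and a formyl C–H···O contact, shields the Re face of C2 of 9 so that the diene adds to its Si face (4S,5R,10S), while the C9 stereocentre sits at the later-forming C10–C5 bond of this asynchronous addition and is expected to have little say.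

Step 7
Reactants: 10 the ring A aldehyde
Product: 11 {(1R,2S,6S)-2-[(4S,5R)-2,2-dimethyl-5-(2-methylprop-1-en-1-yl)-1,3-dioxolan-4-yl]-1,6-dimethyl-4-[(triisopropylsilyl)oxy]cyclohex-3-en-1-yl}methanol
Conditions: NaBH4, MeOH/THF, 0 °C
Reagents that add atoms: none
Why: Borohydride reduction touches only the aldehyde, because the C2 carbonyl is still masked as the silyl enol ether delivered by the cycloaddition.

Step 8
Reactants: 11 the silyl enol ether alcohol
Product: 12 (3S,4R,5S)-3-[(4S,5R)-2,2-dimethyl-5-(2-methylprop-1-en-1-yl)-1,3-dioxolan-4-yl]-4-(hydroxymethyl)-4,5-dimethylcyclohexan-1-one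
Conditions: Bu4NF, AcOH, THF, 0 °C
Reagents that add atoms: none
Why: Fluoride-mediated desilylation with buffered protonation of the enolate releases the C2 ketone without touching the acetonide; no stereocentre lies α to the ketone.

Step 9
Reactants: 12 the hydroxy ketone
Product: 13 (3S,4R,5S)-3-[(4S,5R)-2,2-dimethyl-5-(2-methylprop-1-en-1-yl)-1,3-dioxolan-4-yl]-4-(iodomethyl)-4,5-dimethylcyclohexan-1-one (key-step precursor)
Conditions: PPh3, imidazole, I2, toluene, 80 °C
Reagents that add atoms: iodine, II
Why: Garegg–Samuelsson (Appel-type) iodination, in which iodide displaces the alkoxyphosphonium group; heating compensates for the neopentyl retardation, and C6 is not stereogenic.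

Step 10
Reactants: 13 the neopentyl iodide
Product: 14 (4S,5R,7R,8R,9S,10S)-8,9-(isopropylidenedioxy)eremophil-11-en-2-one (8α,9α-acetonide, 7β-isopropenyl, 10β-H)
Conditions: Ph3SnCo(dmgH)2(py) (15 mol %; dmgH = dimethylglyoximate), i-Pr2NEt, MeCN, blue LEDs, 25 °C
Reagents that add atoms: none
Why: Light releases divalent cobaloxime from the tin–cobalt precatalyst, and low-valent cobalt activates the C6–I bond by electron transfer or iodine abstraction (SN2 is closed at a neopentyl carbon; any C6–Co bond is cleaved by light); the C6 radical adds to C7 of the C7=C11 alkene, the tertiary C11 radical is captured by divalent cobalt, a methyl hydrogen leaves as a cobalt hydride, and the amine deprotonates the hydride to close the cycle. The closest known reaction type is the cobaloxime-catalysed intramolecular Heck-type coupling of unactivated primary alkyl iodides with alkenes. Ring B closes in the 6-exo-trig mode, attack at the less substituted alkene carbon being favoured over 7-endo attack at the fully substituted C11. C7 is set by a chair-like transition state of the cis-dioxolane-fused chain with O8 equatorial, O9 axial and the C7=C11 unit pseudo-equatorial, which puts the isopropenyl group β and trans to O8; the epimer would need C11 syn-axial to C4 and O9. The step needs cyclisation to outrun hydrogen abstraction and needs the terminal alkene: the cis-dioxolane holds C7 close to C6 and turns the allylic C8–H away from it, and the hindered cobaloxime takes one of the six accessible methyl hydrogens and not the ring C7–H.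

Step 11
Reactants: 14 the tricyclic acetonide
Product: 15 (4S,5R,7R,8R,9S,10S)-8,9-dihydroxyeremophil-11-en-2-one
Conditions: AcOH/H2O/THF 3:1:1, 45 °C
Reagents that add atoms: none
Why: Acid-catalysed acetonide hydrolysis under mild aqueous acetic acid frees the cis-diol and spares the isopropenyl group and the ketone.

Step 12
Reactants: 15 the diol; 16 (R)-2-methylbutanoic acid
Product: 17 (4S,5R,7R,8R,9S,10S)-9-hydroxy-8-{[(2R)-2-methylbutanoyl]oxy}eremophil-11-en-2-one
Conditions: DIC, DMAP (cat.), CH2Cl2, 0 °C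
Reagents that add atoms: none
Why: Steglich esterification takes the equatorial C8 hydroxyl, because the axial C9 hydroxyl is shielded by ring A (syn-axial to C4) and can rest as a hemiketal with the C2 ketone; carbodiimide activation at 0 °C keeps the α-stereocentre of the acid intact.

Step 13
Reactants: 17 the C8 monoester; 18 tigloyl chloride ((E)-2-methylbut-2-enoyl chloride)
Product: 19 CNP0312791.1, (4S,5R,7R,8R,9S,10S)-8-{[(2R)-2-methylbutanoyl]oxy}-9-{[(2E)-2-methylbut-2-enoyl]oxy}eremophil-11-en-2-one
Conditions: DMAP, pyridine, toluene, 60 °C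
Reagents that add atoms: none
Why: DMAP-catalysed acylation of the remaining axial alcohol by the acid chloride; acylation at oxygen leaves C9 untouched and the E geometry of the tiglate is the stable one.

**Compound list**

1 | L-arabinose (pyranose form) | OC1OC[C@H](O)[C@H](O)[C@H]1O | starting material
2 | 3,4-O-isopropylidene-L-arabinopyranose | OC1OC[C@@H]2OC(C)(C)O[C@@H]2[C@H]1O | intermediate
3 | 4-O-formyl-2,3-O-isopropylidene-aldehydo-L-erythrose | O=C[C@H]1OC(C)(C)O[C@H]1COC=O | intermediate
4 | 2,3-O-isopropylidene-L-erythrose (furanose lactol) | OC1OC[C@@H]2OC(C)(C)O[C@H]12 | intermediate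
5 | [(4S,5R)-2,2-dimethyl-5-(2-methylprop-1-en-1-yl)-1,3-dioxolan-4-yl]methanol | CC(C)=C[C@H]1OC(C)(C)O[C@H]1CO | intermediate
6 | (4R,5R)-2,2-dimethyl-5-(2-methylprop-1-en-1-yl)-1,3-dioxolane-4-carbaldehyde | CC(C)=C[C@H]1OC(C)(C)O[C@H]1C=O | intermediate
7 | (3E)-4-[(4S,5R)-2,2-dimethyl-5-(2-methylprop-1-en-1-yl)-1,3-dioxolan-4-yl]but-3-en-2-one | CC(C)=C[C@H]1OC(C)(C)O[C@H]1/C=C/C(C)=O | intermediate
8 | triisopropyl({(3E)-4-[(4S,5R)-2,2-dimethyl-5-(2-methylprop-1-en-1-yl)-1,3-dioxolan-4-yl]buta-1,3-dien-2-yl}oxy)silane | CC(C)=C[C@H]1OC(C)(C)O[C@H]1/C=C/C(=C)O[Si](C(C)C)(C(C)C)C(C)C | intermediate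
9 | tiglaldehyde, (E)-2-methylbut-2-enal | C/C=C(\C)C=O | starting material
10 | (1R,2S,6S)-2-[(4S,5R)-2,2-dimethyl-5-(2-methylprop-1-en-1-yl)-1,3-dioxolan-4-yl]-1,6-dimethyl-4-[(triisopropylsilyl)oxy]cyclohex-3-ene-1-carbaldehyde | O=C[C@@]1(C)[C@H](C=C(O[Si](C(C)C)(C(C)C)C(C)C)C[C@@H]1C)[C@@H]2OC(C)(C)O[C@@H]2C=C(C)C | intermediate
11 | {(1R,2S,6S)-2-[(4S,5R)-2,2-dimethyl-5-(2-methylprop-1-en-1-yl)-1,3-dioxolan-4-yl]-1,6-dimethyl-4-[(triisopropylsilyl)oxy]cyclohex-3-en-1-yl}methanol | OC[C@@]1(C)[C@H](C=C(O[Si](C(C)C)(C(C)C)C(C)C)C[C@@H]1C)[C@@H]2OC(C)(C)O[C@@H]2C=C(C)C | intermediate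
12 | (3S,4R,5S)-3-[(4S,5R)-2,2-dimethyl-5-(2-methylprop-1-en-1-yl)-1,3-dioxolan-4-yl]-4-(hydroxymethyl)-4,5-dimethylcyclohexan-1-one | OC[C@@]1(C)[C@H](CC(=O)C[C@@H]1C)[C@@H]2OC(C)(C)O[C@@H]2C=C(C)C | intermediate
13 | (3S,4R,5S)-3-[(4S,5R)-2,2-dimethyl-5-(2-methylprop-1-en-1-yl)-1,3-dioxolan-4-yl]-4-(iodomethyl)-4,5-dimethylcyclohexan-1-one | IC[C@@]1(C)[C@H](CC(=O)C[C@@H]1C)[C@@H]2OC(C)(C)O[C@@H]2C=C(C)C | intermediate
14 | (4S,5R,7R,8R,9S,10S)-8,9-(isopropylidenedioxy)eremophil-11-en-2-one | C=C(C)[C@H]1C[C@@]2(C)[C@H](CC(=O)C[C@@H]2C)[C@@H]3OC(C)(C)O[C@H]13 | intermediate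
15 | (4S,5R,7R,8R,9S,10S)-8,9-dihydroxyeremophil-11-en-2-one | C=C(C)[C@H]1C[C@@]2(C)[C@H](CC(=O)C[C@@H]2C)[C@H](O)[C@@H]1O | intermediate
16 | (R)-2-methylbutanoic acid | CC[C@@H](C)C(=O)O | starting material
17 | (4S,5R,7R,8R,9S,10S)-9-hydroxy-8-{[(2R)-2-methylbutanoyl]oxy}eremophil-11-en-2-one | C=C(C)[C@H]1C[C@@]2(C)[C@H](CC(=O)C[C@@H]2C)[C@H](O)[C@@H]1OC(=O)[C@H](C)CC | intermediate
18 | tigloyl chloride, (E)-2-methylbut-2-enoyl chloride | C/C=C(\C)C(=O)Cl | starting material
19 | CNP0312791.1 | C=C(C)[C@H]1C[C@@]2(C)[C@H](CC(=O)C[C@@H]2C)[C@H](OC(=O)/C(C)=C/C)[C@@H]1OC(=O)[C@H](C)CC | target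

**Step count.** Total: 13 steps. Longest linear sequence: 13 steps, from L-arabinose (1) to 19.

**Steps most likely to fail**

1. Step 10 (key step). The neopentyl radical may be reduced or abstract hydrogen before it cyclises, cobalt may activate the hindered C–I bond only slowly, or hydrogen may be lost toward C7 to give the tetrasubstituted alkene. Fallback: leave the radical manifold and close ring B by a Lewis-acid-promoted intramolecular carbonyl-ene reaction (type 1, as in the citronellal-to-isopulegol cyclisation), which forms the same C6–C7 bond and the same isopropenyl group. It sets out from aldehyde 10. Me2AlCl in CH2Cl2 at −78 °C should give the ring B carbinol with a C6 hydroxyl trans to the isopropenyl group, the 6-hydroxy silyl enol ether F1. NaH, CS2 and MeI convert it into the C6 xanthate F2. Bu3SnH/AIBN in toluene at 110 °C (Barton–McCombie deoxygenation) gives the C6-methylene silyl enol ether F3. Bu4NF/AcOH then returns to the route at 14.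

2. Step 6. The trisubstituted enal may react slowly, so that Mukaiyama-type open-chain addition competes, and endo and facial selectivity may erode if the allylic C9–O stereocentre does not cooperate with the catalyst. Fallback: move the quaternary centre out of the cycloaddition. It sets out from diene 8, which is combined with crotonaldehyde, a more reactive disubstituted enal, under the same catalyst to give the endo adduct with a tertiary C5, the C5-demethyl aldehyde F4. Its potassium enolate (KOt-Bu, THF, −78 °C) is C-methylated with MeI anti to the dioxolane on C10, which returns to the route at 10.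

3. Step 13. Acylation of the axial C9 hydroxyl may be sluggish, since it is shielded by ring A and can add reversibly to the C2 ketone, and forcing conditions invite migration of the C8 acyl group. Fallback: reverse the order of the two acylations so that no acyl group is present while the hindered hydroxyl is forced. It sets out from diol 15, which is silylated at the equatorial C8 hydroxyl (Et3SiCl, imidazole, DMF, −20 °C) to the C8 triethylsilyl ether F5. Tigloyl chloride 18 with DMAP and pyridine at 60 °C gives the C9 tiglate silyl ether F6. HF·pyridine removes the silyl group to give the C9 tiglate C8 alcohol F7. Esterification with 16 (DIC, DMAP, 0 °C) returns to the route at 19.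

**Further compounds**

F1 | step 10 | (4S,5R,7S,8R,9S,10S)-6-hydroxy-8,9-(isopropylidenedioxy)-2-[(triisopropylsilyl)oxy]eremophila-1,11-diene | C=C(C)[C@H]1[C@H](O)[C@@]2(C)[C@H](C=C(O[Si](C(C)C)(C(C)C)C(C)C)C[C@@H]2C)[C@@H]3OC(C)(C)O[C@H]13
F2 | step 10 | O-[C6 of F1] S-methyl carbonodithioate (C6 xanthate) | C=C(C)[C@H]1[C@H](OC(=S)SC)[C@@]2(C)[C@H](C=C(O[Si](C(C)C)(C(C)C)C(C)C)C[C@@H]2C)[C@@H]3OC(C)(C)O[C@H]13
F3 | step 10 | (4S,5R,7R,8R,9S,10S)-8,9-(isopropylidenedioxy)-2-[(triisopropylsilyl)oxy]eremophila-1,11-diene | C=C(C)[C@H]1C[C@@]2(C)[C@H](C=C(O[Si](C(C)C)(C(C)C)C(C)C)C[C@@H]2C)[C@@H]3OC(C)(C)O[C@H]13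
F4 | step 6 | (1R,2S,6S)-2-[(4S,5R)-2,2-dimethyl-5-(2-methylprop-1-en-1-yl)-1,3-dioxolan-4-yl]-6-methyl-4-[(triisopropylsilyl)oxy]cyclohex-3-ene-1-carbaldehyde | O=C[C@H]1[C@H](C=C(O[Si](C(C)C)(C(C)C)C(C)C)C[C@@H]1C)[C@@H]2OC(C)(C)O[C@@H]2C=C(C)C
F5 | step 13 | (4S,5R,7R,8R,9S,10S)-9-hydroxy-8-[(triethylsilyl)oxy]eremophil-11-en-2-one | C=C(C)[C@H]1C[C@@]2(C)[C@H](CC(=O)C[C@@H]2C)[C@H](O)[C@@H]1O[Si](CC)(CC)CC
F6 | step 13 | (4S,5R,7R,8R,9S,10S)-9-{[(2E)-2-methylbut-2-enoyl]oxy}-8-[(triethylsilyl)oxy]eremophil-11-en-2-one | C=C(C)[C@H]1C[C@@]2(C)[C@H](CC(=O)C[C@@H]2C)[C@H](OC(=O)/C(C)=C/C)[C@@H]1O[Si](CC)(CC)CC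
F7 | step 13 | (4S,5R,7R,8R,9S,10S)-8-hydroxy-9-{[(2E)-2-methylbut-2-enoyl]oxy}eremophil-11-en-2-one | C=C(C)[C@H]1C[C@@]2(C)[C@H](CC(=O)C[C@@H]2C)[C@H](OC(=O)/C(C)=C/C)[C@@H]1O
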